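The readings were computed with constants of no real substance; noise was put on by code.

**Early times.** At early times I want one number from each run that I can carry to the flasks asked about.

| flask | X | L | temperature | remark | time |
|---|---|---|---|---|---|
| ochre | 12 mM | 0.10 µM | 15 °C | run made earlier |  |
| green | 12 mM | 0.16 µM | 48 °C | run made earlier |  |
| teal | 18 mM | 0.074 µM | 15 °C | run made earlier |  |
| theta | 12 mM | 0.074 µM | 40 °C |  | 2.5 h |
| beta | 12 mM | 0.074 µM | 20 °C |  | 2.5 h |
| alpha | 12 mM | 0.074 µM | 0 °C |  | 2.5 h |
| zeta | 12 mM | 0.074 µM | 60 °C |  | 2.5 h |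

- ochre (time / h: Q / %, X / %): 0.833: 3, 95; 2.50: 10, 86; 5.00: 16, 74; 6.00: 24, 69
- green (time / min: Q / %, X / %): 15.0: 23, 71; 40.0: 49, 36; 80.0: 68, 5; 120: 70, 2
- teal (time / h: Q / %, X / %): 0.833: 2, 96; 2.50: 4, 87; 5.00: 11, 87; 6.00: 12, 80

(readings scatter by 2 percentage points)

- the flask that comes out highest in amount of Q, in percent of the X charged, or "all alike" when all lie within 1.5 percentage points (theta / beta / alpha / zeta / all alike)
- Q at the end, in percent of the X charged, theta
- Q at the end, in percent of the X charged, beta
- Q at the end, in percent of the X charged, alpha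
- Q at the end, in percent of the X charged, zeta



**Enzyme balance.** L is charged in a far smaller amount than X (0.074 µM against 12 mM), so I write the balance of L: what is charged stays free, sits bound, or is lost. While none is lost, Q should grow steadily with the charge of L. In the ochre run, 24% of Q after 6.00 h gives 4800 h⁻¹, the Q made per hour for each L charged, which I call the turnover rate (the usual turnover frequency).

**First doubts.** Perhaps L is already dying in the ochre run. But its reading at 2.50 h gives 4800 h⁻¹, so the pace shows no sag. Perhaps the rate follows X. The teal run, with 18 mM of X, gives 4860 h⁻¹, no visible change, and the asked flasks hold ochre's 12 mM anyway.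

**Temperature.** The first green reading gives 69000 h⁻¹, so the two temperatures imply an activation energy near 62.1 kJ mol⁻¹. With that, my reckoning of Q is 1.78% in alpha, 11.5% in beta and 58.7% in theta.

**Warm doubt.** At its end the green run has 28.0% of the X charged in neither Q nor X, so something else takes X there. The rule counts no such path, so I trust theta's figure less and expect less Q than it says. Zeta lies beyond every run, and I give it no number.

**The forecast.** The forecast names theta highest, with 52% in theta, 11% in beta, 2% in alpha and 20% in zeta. At the hottest setting it says “the enzyme probably dies within minutes”.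

**The result.** The flask theta comes out highest, with 39.8%, then beta 11.5%, zeta 4.38% and alpha 1.96%.

    G → L + Q (k = 1090 min⁻¹, Ea = 57.0 kJ mol⁻¹)
    L → E (k = 3.68 × 10⁻⁴ min⁻¹, Ea = 267 kJ mol⁻¹)
    X + Q → J (k = 0.720 M⁻¹ min⁻¹, Ea = 56.0 kJ mol⁻¹)
    X + L ⇌ G (K = 180 M⁻¹, k = 2.64 × 10⁶ M⁻¹ s⁻¹, Ea = 19.0 kJ mol⁻¹, ΔH = 14.0 kJ mol⁻¹)
    (constants at 40 °C)

In alpha at 2.50 h, G holds 49.0% of the enzyme, L 51.0% and E 0%, and Q stands at 1.96% against my reckoned 1.78%. Read at 10 h, the same flask is reckoned by the turnover rate at 7.12%. It holds 7.14% of Q, with 1.56% of J and 91% of X.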